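**Plan**
1. Retrosynthetic cuts, in order: the exocyclic C=CH2 and the acid (back to a CH2CO2Me arm on C2), the ring bond C3–C4 (made as C3=C4 by ring-closing metathesis), the ether bond O1–C6, the C5 vinyl and C5–chain bonds (back to a malonate), and the extra CH2 of the homofarnesyl chain (back to farnesol).
2. Enabling feature: in the oxane ring (O1, C2 carrying the acrylic acid, C3, C4, C5 carrying the chain, C6) the bond C3–C4 has the two stereocentres C2 and C5 as its direct neighbours. Each can therefore be made separately as a vinyl-bearing stereocentre and the ring closed between the two vinyl groups, with no step that could equilibrate the less stable cis ring.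
3. Forward order: farnesol → homofarnesyl iodide → malonate → prochiral diol → (R)-2-homofarnesylbut-3-en-1-ol; its triflate etherifies (S)-methyl 3-hydroxypent-4-enoate; metathesis closes the only ring; diimide saturates C3=C4; α-methylenation and saponification finish.
4. Stereochemistry: C5 from lipase desymmetrisation of the diol, C2 from lipase resolution of the hydroxy ester; cis results from pairing the (R)-alcohol with the (S)-hydroxy ester, and no later step touches either centre; the two E olefins come from (2E,6E)-farnesol.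

Key step: step 14

**Assumptions**
- Racemic methyl 3-hydroxypent-4-enoate is taken as a purchasable compound.
- Lipase PS is assumed to follow its empirical size rules, acetylating the (S)-hydroxy ester (vinyl medium, CH2CO2Me large) and the pro-R hydroxymethyl arm of the diol faster; both configurations are to be confirmed (Mosher esters) before the fragments are joined.

**Route**

Step 1
Reactants: 1 (2E,6E)-farnesol
Product: 2 (2E,6E)-farnesal
Conditions: TEMPO (10 mol %), PhI(OAc)2 (1.1 equiv), CH2Cl2, rt
Reagents that add atoms: none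
Why: Nitroxyl-catalysed oxidation of a primary allylic alcohol stops at the aldehyde under near-neutral conditions and should not isomerise the 2E olefin.

Step 2
Reactants: 2 (2E,6E)-farnesal
Product: 3 (3E,7E)-4,8,12-trimethyltrideca-1,3,7,11-tetraene
Conditions: Ph3PCH3Br, KOtBu, THF, 0 °C to rt
Reagents that add atoms: methyltriphenylphosphonium bromide, C[P+](c1ccccc1)(c1ccccc1)c1ccccc1.[Br-]
Why: Wittig methylenation of an enal is fast and leaves the trisubstituted olefins and their geometry untouched.

Step 3
Reactants: 3 (3E,7E)-4,8,12-trimethyltrideca-1,3,7,11-tetraene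
Product: 5 (3E,7E)-homofarnesol, via B-homofarnesyl-9-borabicyclo[3.3.1]nonane 4 (not isolated)
Conditions: 9-borabicyclo[3.3.1]nonane (9-BBN, 1.1 equiv), THF, 0 °C to rt; then NaOH, H2O2, H2O, 0 °C
Reagents that add atoms: hydrogen peroxide, OO
Why: Hydroboration–oxidation with a bulky dialkylborane attacks only the monosubstituted end of the diene and places boron on the terminal carbon, the same way homogeraniol is made from the geranial-derived triene.

Step 4
Reactants: 5 (3E,7E)-homofarnesol
Product: 6 (3E,7E)-homofarnesyl iodide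
Conditions: I2, PPh3, imidazole, CH2Cl2, 0 °C
Reagents that add atoms: iodine, II
Why: Appel-type iodination of a primary alcohol proceeds by SN2 displacement of the oxyphosphonium group under conditions that do not touch the olefins.

Step 5
Reactants: 7 diethyl malonate; 6 (3E,7E)-homofarnesyl iodide
Product: 9 diethyl 2-homofarnesylmalonate, via sodium diethyl malonate 8 (not isolated)
Conditions: 7 (3 equiv), NaH (2.5 equiv), THF/DMF, 0 °C; then 6, 50 °C
Reagents that add atoms: none
Why: Malonic ester alkylation with a primary iodide is a standard SN2 reaction, and the excess of the soft enolate suppresses both dialkylation and elimination to the diene.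

Step 6
Reactants: 9 diethyl 2-homofarnesylmalonate
Product: 10 2-homofarnesylpropane-1,3-diol
Conditions: LiAlH4, THF, 0 °C to rt; aqueous NaOH work-up
Reagents that add atoms: none
Why: Hydride reduction of a monoalkylmalonate to the 2-substituted propane-1,3-diol is routine and leaves isolated olefins alone.

Step 7
Reactants: 10 2-homofarnesylpropane-1,3-diol
Product: 11 (2R,5E,9E)-2-(hydroxymethyl)-6,10,14-trimethylpentadeca-5,9,13-trien-1-yl acetate
Conditions: lipase PS (Burkholderia cepacia, immobilised), vinyl acetate, iPr2O, rt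
Reagents that add atoms: vinyl acetate, C=COC(C)=O
Why: Lipase desymmetrisation of a prochiral 2-substituted propane-1,3-diol by irreversible transesterification should acetylate the pro-R hydroxymethyl arm, so the enzyme sets the stereocentre that becomes C5, and running slightly past full consumption of 10 drains the minor enantiomer into the diacetate.

Step 8
Reactants: 11 (2R,5E,9E)-2-(hydroxymethyl)-6,10,14-trimethylpentadeca-5,9,13-trien-1-yl acetate
Product: 12 (2S,5E,9E)-2-formyl-6,10,14-trimethylpentadeca-5,9,13-trien-1-yl acetate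
Conditions: Dess–Martin periodinane, pyridine, CH2Cl2, 0 °C; crude aldehyde used at once
Reagents that add atoms: none
Why: Dess–Martin oxidation under buffered, non-basic conditions gives the aldehyde without 1,3-acetyl migration (which would racemise 11) and without β-elimination of acetate.

Step 9
Reactants: 12 (2S,5E,9E)-2-formyl-6,10,14-trimethylpentadeca-5,9,13-trien-1-yl acetate
Product: 13 (2R,5E,9E)-2-ethenyl-6,10,14-trimethylpentadeca-5,9,13-trien-1-yl acetate
Conditions: Ph3PCH3Br, KN(SiMe3)2, THF, −78 °C; add 12; −78 to 0 °C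
Reagents that add atoms: methyltriphenylphosphonium bromide, C[P+](c1ccccc1)(c1ccccc1)c1ccccc1.[Br-]
Why: Wittig methylenation with the unstabilised ylide adds to the aldehyde at −78 °C faster than it enolises it or attacks the acetate, so the stereocentre should be carried through unchanged.

Step 10
Reactants: 13 (2R,5E,9E)-2-ethenyl-6,10,14-trimethylpentadeca-5,9,13-trien-1-yl acetate
Product: 14 (2R,5E,9E)-2-ethenyl-6,10,14-trimethylpentadeca-5,9,13-trien-1-ol
Conditions: K2CO3 (0.2 equiv), MeOH, rt
Reagents that add atoms: none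
Why: Base-catalysed methanolysis of a primary acetate is mild and cannot affect the now non-epimerisable stereocentre.

Step 11
Reactants: 15 racemic methyl 3-hydroxypent-4-enoate
Product: 16 methyl (3S)-3-acetoxypent-4-enoate
Conditions: lipase PS, vinyl acetate, MTBE, 30 °C, stopped below half conversion; chromatography
Reagents that add atoms: vinyl acetate, C=COC(C)=O
Why: Lipase kinetic resolution of a secondary alcohol by transesterification should acetylate the (S)-enantiomer (vinyl in the medium pocket, CH2CO2Me in the large one), leaving the (R)-alcohol to be separated, so the C2 stereocentre is selected by the enzyme.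

Step 12
Reactants: 16 methyl (3S)-3-acetoxypent-4-enoate
Product: 17 methyl (3S)-3-hydroxypent-4-enoate
Conditions: methanolic HCl (0.2 equiv), MeOH, rt
Reagents that add atoms: none
Why: Acid-catalysed transesterification removes the acetate by acyl–oxygen cleavage, so the configuration is retained, and it avoids the base-induced elimination of a β-acetoxy ester to the dienoate.

Step 13
Reactants: 14 (2R,5E,9E)-2-ethenyl-6,10,14-trimethylpentadeca-5,9,13-trien-1-ol; 17 methyl (3S)-3-hydroxypent-4-enoate
Product: 19 methyl (3S)-3-{[(2R,5E,9E)-2-ethenyl-6,10,14-trimethylpentadeca-5,9,13-trien-1-yl]oxy}pent-4-enoate, via primary triflate 18 (not isolated)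
Conditions: Tf2O (1.1 equiv), 2,6-di-tert-butyl-4-methylpyridine (2.5 equiv), CH2Cl2, −78 °C; then 17 (2 equiv), −78 °C to rt
Reagents that add atoms: none
Why: O-alkylation of a neutral alcohol by a primary alkyl triflate with a hindered pyridine as acid scavenger is an SN2 ether synthesis in which the β-hydroxy ester never becomes an alkoxide (no retro-aldol, no elimination), and neither stereocentre takes part.

Step 14
Reactants: 19 methyl (3S)-3-{[(2R,5E,9E)-2-ethenyl-6,10,14-trimethylpentadeca-5,9,13-trien-1-yl]oxy}pent-4-enoate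
Product: 20 methyl 2-[(2S,5R)-5-[(3E,7E)-4,8,12-trimethyltrideca-3,7,11-trien-1-yl]-5,6-dihydro-2H-pyran-2-yl]acetate (cis)
Conditions: RuCl2(=CHPh)(PCy3)2 (first-generation Grubbs catalyst, 5 mol %), CH2Cl2 (5 mM), 40 °C, argon purge
Reagents that add atoms: none
Why: The ruthenium benzylidene exchanges with one terminal vinyl group, the resulting alkylidene adds to the other vinyl group to give a ruthenacyclobutane, and cycloreversion forms C3=C4 and a ruthenium methylidene that carries the cycle while ethylene escapes (Chauvin mechanism). The closest known reaction is the ring-closing metathesis of allyl homoallyl ethers to 3,6-dihydro-2H-pyrans. The single ring is closed as a six-membered ring by joining the two terminal olefin carbons C3 and C4, the new double bond being endocyclic and necessarily cis. No stereocentre is formed and no bond to C2 or C5 is broken, so the cis relationship set by pairing 17 with 14 enters the ring unchanged. The selectivity needed is for the two monosubstituted vinyl groups over the three trisubstituted chain olefins, the nearest of which forms a 1,6-diene with the C5 vinyl group and could close a cyclopentene with loss of the chain; the first-generation catalyst, which engages trisubstituted olefins only sluggishly, together with high dilution and a stop at full conversion, should secure it.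

Step 15
Reactants: 20 methyl 2-[(2S,5R)-5-homofarnesyl-5,6-dihydro-2H-pyran-2-yl]acetate
Product: 21 methyl 2-[(2R,5R)-5-[(3E,7E)-4,8,12-trimethyltrideca-3,7,11-trien-1-yl]oxan-2-yl]acetate (cis)
Conditions: 2-nitrobenzenesulfonyl hydrazide (portions), Et3N, CH2Cl2, rt
Reagents that add atoms: none
Why: Diimide reduction transfers H2 in a concerted syn fashion and is much faster for a cis-disubstituted ring olefin than for trisubstituted ones, so only C3=C4 should be saturated (the C2 descriptor changes only through the priority rules).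

Step 16
Reactants: 21 methyl 2-[(2R,5R)-5-homofarnesyloxan-2-yl]acetate
Product: 23 methyl 3-(dimethylamino)-2-[(2R,5R)-5-homofarnesyloxan-2-yl]propanoate (both epimers at the α-carbon), via lithium ester enolate 22 (not isolated)
Conditions: LiN(iPr)2 (1.2 equiv), THF, −78 °C; then CH2=NMe2+ I− (2 equiv), −78 °C to rt
Reagents that add atoms: N,N-dimethylmethyleneiminium iodide (Eschenmoser's salt), C=[N+](C)C.[I-]
Why: Mannich aminomethylation of a lithium ester enolate is reliable, the enolate at −78 °C does not expel the β-ring oxygen, and the new α-stereocentre is irrelevant because it becomes sp2 in the next step.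

Step 17
Reactants: 23 methyl 3-(dimethylamino)-2-[(2R,5R)-5-homofarnesyloxan-2-yl]propanoate
Product: 25 methyl 2-[(2R,5R)-5-homofarnesyloxan-2-yl]prop-2-enoate, via trimethylammonium iodide 24 (not isolated)
Conditions: MeI, MeOH, rt; evaporate; DBU, CH2Cl2, 0 °C to rt
Reagents that add atoms: none
Why: Quaternisation followed by base-induced β-elimination of trimethylamine (Hofmann-type, E1cB) is the standard second half of the Eschenmoser α-methylenation of esters.

Step 18
Reactants: 25 methyl 2-[(2R,5R)-5-homofarnesyloxan-2-yl]prop-2-enoate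
Product: 27 rhopaloic acid B, via lithium carboxylate 26 (not isolated)
Conditions: LiOH, THF/H2O, rt; then 1 M HCl to pH 3, 0 °C
Reagents that add atoms: lithium hydroxide, [Li+].[OH-]
Why: Saponification of the methyl ester in a medium free of alkoxide avoids conjugate addition to the acrylate, and brief cold acidification should not affect the ring or the polyene.

**Compound list**
1 | (2E,6E)-farnesol | OC/C=C(\C)CC/C=C(\C)CCC=C(C)C | starting material
2 | (2E,6E)-farnesal | O=C/C=C(\C)CC/C=C(\C)CCC=C(C)C | intermediate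
3 | (3E,7E)-4,8,12-trimethyltrideca-1,3,7,11-tetraene | C=C/C=C(\C)CC/C=C(\C)CCC=C(C)C | intermediate
4 | B-[(3E,7E)-4,8,12-trimethyltrideca-3,7,11-trien-1-yl]-9-borabicyclo[3.3.1]nonane | B1(C2CCCC1CCC2)CC/C=C(\C)CC/C=C(\C)CCC=C(C)C | intermediate (not isolated)
5 | (3E,7E)-homofarnesol, (3E,7E)-4,8,12-trimethyltrideca-3,7,11-trien-1-ol | OCC/C=C(\C)CC/C=C(\C)CCC=C(C)C | intermediate
6 | (3E,7E)-homofarnesyl iodide | ICC/C=C(\C)CC/C=C(\C)CCC=C(C)C | intermediate
7 | diethyl malonate | CCOC(=O)CC(=O)OCC | starting material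
8 | sodium diethyl malonate (enolate) | [Na+].CCOC(=O)[CH-]C(=O)OCC | intermediate (not isolated)
9 | diethyl 2-[(3E,7E)-4,8,12-trimethyltrideca-3,7,11-trien-1-yl]malonate | CCOC(=O)C(CC/C=C(\C)CC/C=C(\C)CCC=C(C)C)C(=O)OCC | intermediate
10 | 2-[(3E,7E)-4,8,12-trimethyltrideca-3,7,11-trien-1-yl]propane-1,3-diol | OCC(CO)CC/C=C(\C)CC/C=C(\C)CCC=C(C)C | intermediate
11 | (2R,5E,9E)-2-(hydroxymethyl)-6,10,14-trimethylpentadeca-5,9,13-trien-1-yl acetate | CC(=O)OC[C@@H](CO)CC/C=C(\C)CC/C=C(\C)CCC=C(C)C | intermediate
12 | (2S,5E,9E)-2-formyl-6,10,14-trimethylpentadeca-5,9,13-trien-1-yl acetate | CC(=O)OC[C@@H](C=O)CC/C=C(\C)CC/C=C(\C)CCC=C(C)C | intermediate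
13 | (2R,5E,9E)-2-ethenyl-6,10,14-trimethylpentadeca-5,9,13-trien-1-yl acetate | CC(=O)OC[C@@H](C=C)CC/C=C(\C)CC/C=C(\C)CCC=C(C)C | intermediate
14 | (2R,5E,9E)-2-ethenyl-6,10,14-trimethylpentadeca-5,9,13-trien-1-ol, (R)-2-homofarnesylbut-3-en-1-ol | OC[C@@H](C=C)CC/C=C(\C)CC/C=C(\C)CCC=C(C)C | intermediate
15 | racemic methyl 3-hydroxypent-4-enoate | C=CC(O)CC(=O)OC | starting material
16 | methyl (3S)-3-acetoxypent-4-enoate | C=C[C@@H](OC(C)=O)CC(=O)OC | intermediate
17 | methyl (3S)-3-hydroxypent-4-enoate | C=C[C@@H](O)CC(=O)OC | intermediate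
18 | (2R,5E,9E)-2-ethenyl-6,10,14-trimethylpentadeca-5,9,13-trien-1-yl trifluoromethanesulfonate | FC(F)(F)S(=O)(=O)OC[C@@H](C=C)CC/C=C(\C)CC/C=C(\C)CCC=C(C)C | intermediate (not isolated)
19 | methyl (3S)-3-{[(2R,5E,9E)-2-ethenyl-6,10,14-trimethylpentadeca-5,9,13-trien-1-yl]oxy}pent-4-enoate | COC(=O)C[C@@H](C=C)OC[C@@H](C=C)CC/C=C(\C)CC/C=C(\C)CCC=C(C)C | intermediate (metathesis precursor)
20 | methyl 2-[(2S,5R)-5-[(3E,7E)-4,8,12-trimethyltrideca-3,7,11-trien-1-yl]-5,6-dihydro-2H-pyran-2-yl]acetate (cis) | COC(=O)C[C@H]1C=C[C@@H](CC/C=C(\C)CC/C=C(\C)CCC=C(C)C)CO1 | intermediate (metathesis product)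
21 | methyl 2-[(2R,5R)-5-[(3E,7E)-4,8,12-trimethyltrideca-3,7,11-trien-1-yl]oxan-2-yl]acetate (cis) | COC(=O)C[C@H]1CC[C@@H](CC/C=C(\C)CC/C=C(\C)CCC=C(C)C)CO1 | intermediate
22 | lithium enolate of 21 | [Li+].COC([O-])=C[C@H]1CC[C@@H](CC/C=C(\C)CC/C=C(\C)CCC=C(C)C)CO1 | intermediate (not isolated)
23 | methyl 3-(dimethylamino)-2-[(2R,5R)-5-homofarnesyloxan-2-yl]propanoate (α-epimers) | COC(=O)C(CN(C)C)[C@H]1CC[C@@H](CC/C=C(\C)CC/C=C(\C)CCC=C(C)C)CO1 | intermediate
24 | {3-methoxy-3-oxo-2-[(2R,5R)-5-homofarnesyloxan-2-yl]propyl}trimethylammonium iodide | [I-].COC(=O)C(C[N+](C)(C)C)[C@H]1CC[C@@H](CC/C=C(\C)CC/C=C(\C)CCC=C(C)C)CO1 | intermediate (not isolated)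
25 | methyl 2-[(2R,5R)-5-homofarnesyloxan-2-yl]prop-2-enoate (rhopaloic acid B methyl ester) | COC(=O)C(=C)[C@H]1CC[C@@H](CC/C=C(\C)CC/C=C(\C)CCC=C(C)C)CO1 | intermediate
26 | lithium 2-[(2R,5R)-5-homofarnesyloxan-2-yl]prop-2-enoate | [Li+].[O-]C(=O)C(=C)[C@H]1CC[C@@H](CC/C=C(\C)CC/C=C(\C)CCC=C(C)C)CO1 | intermediate (not isolated)
27 | rhopaloic acid B, 2-[(2R,5R)-5-[(3E,7E)-4,8,12-trimethyltrideca-3,7,11-trien-1-yl]oxan-2-yl]prop-2-enoic acid | C=C(C(=O)O)[C@H]1CC[C@@H](CC/C=C(\C)CC/C=C(\C)CCC=C(C)C)CO1 | target

**Count**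
Total steps: 18. Longest linear sequence: 16 (steps 1–10, then 13–18); steps 11–12 form the short side branch.

**Steps most likely to fail**

Step 13. The neutral O-alkylation may stall, because an un-ionised secondary hydroxyl attacks a β-branched primary triflate only slowly, and in that time the triflate can be lost by elimination or by participation of the C5 vinyl group or the nearest chain olefin. The fallback carries the ester at the alcohol oxidation level so that a true alkoxide can be used. Setting out from 17, LiAlH4 reduction should give (3S)-pent-4-ene-1,3-diol F1, and selective silylation of the primary hydroxyl (tert-butyldiphenylsilyl chloride, imidazole) (3S)-5-[(tert-butyldiphenylsilyl)oxy]pent-1-en-3-ol F2. Its sodium alkoxide (NaH, THF, 0 °C) is alkylated with triflate 18 (made from 14 as before) in a Williamson ether synthesis to the silyl-protected diene ether F3. Bu4NF frees the primary alcohol F4, TEMPO/PhI(OAc)2 in MeCN–water oxidises it to the carboxylic acid F5, and Me3SiCHN2 in MeOH esterifies it, which comes back to the route at 19.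

Step 9. The basic ylide may enolise the β-acetoxy aldehyde, leading to β-elimination of acetate or erosion of the C5 configuration. The fallback keeps a silyl ether, not an acetate, on the arm that survives; this needs the enantiomeric monoacetate, reached by running the same enzyme in the hydrolytic direction. Setting out from 10, Ac2O/pyridine gives the diacetate F6, and lipase PS in pH 7 phosphate buffer hydrolyses the same pro-R arm to give the (S)-monoacetate F7. TBSCl/imidazole then gives the silyl ether acetate F8, K2CO3/MeOH the mono-silylated alcohol F9, Dess–Martin oxidation the β-silyloxy aldehyde F10 (a configurationally robust aldehyde type), Wittig methylenation the silyl ether F11, and Bu4NF returns to the route at 14.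

Step 14. The ruthenium alkylidene may load on the C5 vinyl group and close onto the nearest trisubstituted chain olefin, cutting off the chain as a cyclopentene is formed; a more active catalyst such as the second-generation complex RuCl2(=CHPh)(PCy3)(H2IMes) would make this worse. The fallback biases initiation to the C2 vinyl group by making the C5 olefin 1,2-disubstituted. Setting out from 12, Wittig reaction with ethylidenetriphenylphosphorane gives the (Z)-propenyl acetate F12 and methanolysis the alcohol F13. Triflation to the triflate F14 and O-alkylation of 17 as in step 13 give the propenyl vinyl ether F15. Metathesis then starts at the only monosubstituted olefin and closes onto the propenyl group with loss of propene, which comes back to the route at 20.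

**Further compounds**
F1 | step 13 | (3S)-pent-4-ene-1,3-diol | C=C[C@@H](O)CCO
F2 | step 13 | (3S)-5-[(tert-butyldiphenylsilyl)oxy]pent-1-en-3-ol | C=C[C@@H](O)CCO[Si](c1ccccc1)(c1ccccc1)C(C)(C)C
F3 | step 13 | tert-butyl{[(3S)-3-{[(2R,5E,9E)-2-ethenyl-6,10,14-trimethylpentadeca-5,9,13-trien-1-yl]oxy}pent-4-en-1-yl]oxy}diphenylsilane | CC(C)(C)[Si](c1ccccc1)(c1ccccc1)OCC[C@@H](C=C)OC[C@@H](C=C)CC/C=C(\C)CC/C=C(\C)CCC=C(C)C
F4 | step 13 | (3S)-3-{[(2R,5E,9E)-2-ethenyl-6,10,14-trimethylpentadeca-5,9,13-trien-1-yl]oxy}pent-4-en-1-ol | OCC[C@@H](C=C)OC[C@@H](C=C)CC/C=C(\C)CC/C=C(\C)CCC=C(C)C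
F5 | step 13 | (3S)-3-{[(2R,5E,9E)-2-ethenyl-6,10,14-trimethylpentadeca-5,9,13-trien-1-yl]oxy}pent-4-enoic acid | OC(=O)C[C@@H](C=C)OC[C@@H](C=C)CC/C=C(\C)CC/C=C(\C)CCC=C(C)C
F6 | step 9 | 2-[(3E,7E)-4,8,12-trimethyltrideca-3,7,11-trien-1-yl]propane-1,3-diyl diacetate | CC(=O)OCC(COC(C)=O)CC/C=C(\C)CC/C=C(\C)CCC=C(C)C
F7 | step 9 | (2S,5E,9E)-2-(hydroxymethyl)-6,10,14-trimethylpentadeca-5,9,13-trien-1-yl acetate | CC(=O)OC[C@H](CO)CC/C=C(\C)CC/C=C(\C)CCC=C(C)C
F8 | step 9 | (2R,5E,9E)-2-{[(tert-butyldimethylsilyl)oxy]methyl}-6,10,14-trimethylpentadeca-5,9,13-trien-1-yl acetate | CC(=O)OC[C@H](CO[Si](C)(C)C(C)(C)C)CC/C=C(\C)CC/C=C(\C)CCC=C(C)C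
F9 | step 9 | (2R,5E,9E)-2-{[(tert-butyldimethylsilyl)oxy]methyl}-6,10,14-trimethylpentadeca-5,9,13-trien-1-ol | OC[C@H](CO[Si](C)(C)C(C)(C)C)CC/C=C(\C)CC/C=C(\C)CCC=C(C)C
F10 | step 9 | (2S,5E,9E)-2-{[(tert-butyldimethylsilyl)oxy]methyl}-6,10,14-trimethylpentadeca-5,9,13-trienal | O=C[C@H](CO[Si](C)(C)C(C)(C)C)CC/C=C(\C)CC/C=C(\C)CCC=C(C)C
F11 | step 9 | tert-butyl{[(2R,5E,9E)-2-ethenyl-6,10,14-trimethylpentadeca-5,9,13-trien-1-yl]oxy}dimethylsilane | C=C[C@H](CO[Si](C)(C)C(C)(C)C)CC/C=C(\C)CC/C=C(\C)CCC=C(C)C
F12 | step 14 | (2R,5E,9E)-6,10,14-trimethyl-2-[(1Z)-prop-1-en-1-yl]pentadeca-5,9,13-trien-1-yl acetate | CC(=O)OC[C@@H](/C=C\C)CC/C=C(\C)CC/C=C(\C)CCC=C(C)C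
F13 | step 14 | (2R,5E,9E)-6,10,14-trimethyl-2-[(1Z)-prop-1-en-1-yl]pentadeca-5,9,13-trien-1-ol | OC[C@@H](/C=C\C)CC/C=C(\C)CC/C=C(\C)CCC=C(C)C
F14 | step 14 | (2R,5E,9E)-6,10,14-trimethyl-2-[(1Z)-prop-1-en-1-yl]pentadeca-5,9,13-trien-1-yl trifluoromethanesulfonate | FC(F)(F)S(=O)(=O)OC[C@@H](/C=C\C)CC/C=C(\C)CC/C=C(\C)CCC=C(C)C
F15 | step 14 | methyl (3S)-3-{[(2R,5E,9E)-6,10,14-trimethyl-2-[(1Z)-prop-1-en-1-yl]pentadeca-5,9,13-trien-1-yl]oxy}pent-4-enoate | COC(=O)C[C@@H](C=C)OC[C@@H](/C=C\C)CC/C=C(\C)CC/C=C(\C)CCC=C(C)C
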